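**Retrosynthetic overview**

- Ring C of the target is cut at C4–C4a and at O1–C2. This gives an A-ring phenol and a B-ring aroylacetate (ring B plus C2, C3 and C4). Both bonds are made in one thermal operation, the last step.
- The strategy rests on the A-ring fragment, 2,4-dimethoxybenzene-1,3,5-triol. Its only ring C–H (the future C4a) lies on a mirror plane that runs through C4a and the C7 oxygen, and the two hydroxyls beside it (the future O1 and 5-OH) are equivalent. Only the 5,7-dihydroxy-6,8-dimethoxy pattern can therefore form.
- The triol comes from 1,3,5-tris(benzyloxy)benzene by dibromination, double copper-catalysed methoxylation and hydrogenolysis. The ketoester comes from 2,3-dimethoxybenzoic acid and potassium ethyl malonate.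
- Ring order: rings A and B are bought as benzenes. Ring C, the pyran-4-one, is the only ring made and is closed last, C4–C4a before O1–C2.

Key step: step 5

Remark on the chemistry: the target has no stereocentre and no stereogenic double bond, so no SMILES carries a stereodescriptor. The two magnesium intermediates of the ketoester step are drawn as simple salts (dianion plus Mg2+) of the chelates present in solution. In that step the imidazolyl group of 1,1'-carbonyldiimidazole is carried only in intermediate 7 and the magnesium of MgCl2 only in intermediates 8 and 9, so neither reagent contributes an atom to ketoester 10.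

**Route**

Step 1
Reactants: 1 1,3,5-tris(benzyloxy)benzene
Product: 2 2,4-dibromo-1,3,5-tris(benzyloxy)benzene
Conditions: NBS (2.05 equiv), MeCN–CH2Cl2, 0 °C to rt, dark
Reagents that add atoms: N-bromosuccinimide O=C1CCC(=O)N1Br
Why: Electrophilic aromatic bromination: each ring C–H of 1 is activated by three alkoxy groups whereas the benzyl phenyl rings are not, and each bromine slows the next substitution, so two equivalents of NBS in a cold polar medium without light should stop at the dibromide and avoid radical benzylic bromination.

Step 2
Reactants: 2 2,4-dibromo-1,3,5-tris(benzyloxy)benzene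
Product: 3 1,3,5-tris(benzyloxy)-2,4-dimethoxybenzene
Conditions: NaOMe (10 equiv, 25% in MeOH), CuBr (0.4 equiv), DMF, 110 °C, argon
Reagents that add atoms: sodium methoxide C[O-].[Na+]
Why: Ullmann-type ether synthesis: methoxide replaces both aryl bromides under catalysis by monovalent copper, a reaction known for 2-bromo-1,3-dialkoxyarenes, while the benzyl aryl ethers and the remaining ring C–H are inert to NaOMe in DMF.

Step 3
Reactants: 3 1,3,5-tris(benzyloxy)-2,4-dimethoxybenzene
Product: 4 2,4-dimethoxybenzene-1,3,5-triol
Conditions: H2 (1 atm), 10% Pd/C, EtOAc–MeOH, rt; filtered through Celite under argon, evaporated, used at once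
Reagents that add atoms: none
Why: Catalytic hydrogenolysis: the three benzylic C–O bonds are cleaved over palladium on carbon while the aryl methyl ethers and the arene are untouched, and toluene is the only coproduct, so the oxygen-sensitive triol can be taken on without purification.

Step 4
Reactants: 5 2,3-dimethoxybenzoic acid; 6 potassium ethyl malonate
Product: 10 ethyl 3-(2,3-dimethoxyphenyl)-3-oxopropanoate, via acyl imidazolide 7 (not isolated), via magnesium malonate enolate 8 (not isolated), via magnesium acylmalonate 9 (not isolated)
Conditions: 5, CDI (1.1 equiv), THF, rt; separately 6 (2 equiv), MgCl2 (2.2 equiv), Et3N (3 equiv), MeCN, rt; solutions combined, rt to 40 °C; 1 M HCl quench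
Reagents that add atoms: 1,1'-carbonyldiimidazole O=C(n1ccnc1)n1ccnc1; magnesium chloride [Mg+2].[Cl-].[Cl-]
Why: Decarboxylative Claisen-type acylation of a malonate half-ester: CDI turns 5 into imidazolide 7, the chelated magnesium enolate 8 formed with MgCl2 and Et3N is acylated at carbon to give 9, and on acidification the β-keto acid loses CO2, which should deliver the mono-acylated β-ketoester under conditions the aryl methyl ethers tolerate.

Step 5
Reactants: 4 2,4-dimethoxybenzene-1,3,5-triol; 10 ethyl 3-(2,3-dimethoxyphenyl)-3-oxopropanoate
Product: 13 5,7-dihydroxy-6,8,2',3'-tetramethoxyflavone, via aroylketene 11 (not isolated), via aryl diketone 12 (not isolated)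
Conditions: 4, 10 (2.5 equiv), neat melt, microwave heating, 240 °C, argon sweep to carry off EtOH and H2O, 15 min; then K2CO3, MeOH–H2O, rt, 15 min; 1 M HCl
Reagents that add atoms: none
Why: On heating, 10 loses ethanol to give aroylketene 11, whose ketene carbon is attacked by C6 of 4 (the future C4a, para to one hydroxyl and ortho to two) to form the C4–C4a bond and, after tautomerisation, the hydrogen-bonded 2-hydroxyaryl 1,3-diketone 12; phenol O-acylation by 11 also occurs but is reversible at this temperature, so material should drain through the irreversible C-acylation. A hydroxyl ortho to the new acyl group then adds to the aryl ketone carbonyl (6-exo-trig) to form the O1–C2 bond, and loss of water from the hemiketal gives ring C as the aromatic pyran-4-one, so the free 5-OH and 7-OH of 13 should emerge directly. The closest known reaction is the Mentzer pyrone synthesis, the acid-free thermal condensation of phloroglucinol with ethyl aroylacetates to 5,7-dihydroxyflavones, and 4 is comparably electron-rich. The step needs chemoselectivity for attack of the ring carbon on the ester-derived ketene carbon (flavone) over attack on the ketone (Pechmann route to a 4-arylcoumarin), which the absence of acid secures. Regioselectivity is secured by the substrate alone: 4 has one ring C–H and a mirror plane through it, so either flanking hydroxyl closes to the same 5,7-dihydroxy-6,8-dimethoxy product. No stereocentre is formed, and the brief carbonate treatment only cleaves aroylacetate esters that excess 11 may leave on the phenols.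

**Compound list**

1 | 1,3,5-tris(benzyloxy)benzene | c1ccc(COc2cc(OCc3ccccc3)cc(OCc3ccccc3)c2)cc1 | starting material
2 | 2,4-dibromo-1,3,5-tris(benzyloxy)benzene | Brc1c(OCc2ccccc2)cc(OCc2ccccc2)c(Br)c1OCc1ccccc1 | intermediate
3 | 1,3,5-tris(benzyloxy)-2,4-dimethoxybenzene | COc1c(OCc2ccccc2)cc(OCc2ccccc2)c(OC)c1OCc1ccccc1 | intermediate
4 | 2,4-dimethoxybenzene-1,3,5-triol | COc1c(O)cc(O)c(OC)c1O | intermediate
5 | 2,3-dimethoxybenzoic acid | COc1cccc(C(=O)O)c1OC | starting material
6 | potassium ethyl malonate (potassium 3-ethoxy-3-oxopropanoate) | CCOC(=O)CC(=O)[O-].[K+] | starting material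
7 | (2,3-dimethoxyphenyl)(1H-imidazol-1-yl)methanone (acyl imidazolide, not isolated) | COc1cccc(C(=O)n2ccnc2)c1OC | intermediate
8 | magnesium enolate of ethyl malonate (magnesium salt of the malonate half-ester dianion, not isolated) | CCOC([O-])=CC(=O)[O-].[Mg+2] | intermediate
9 | magnesium salt of the enolised 2-(2,3-dimethoxybenzoyl)malonic acid monoethyl ester (not isolated) | CCOC(=O)C(C(=O)[O-])=C([O-])c1cccc(OC)c1OC.[Mg+2] | intermediate
10 | ethyl 3-(2,3-dimethoxyphenyl)-3-oxopropanoate | CCOC(=O)CC(=O)c1cccc(OC)c1OC | intermediate
11 | (2,3-dimethoxybenzoyl)ketene, 3-(2,3-dimethoxyphenyl)prop-1-ene-1,3-dione (not isolated) | O=C=CC(=O)c1cccc(OC)c1OC | intermediate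
12 | 1-(2,3-dimethoxyphenyl)-3-(2,4,6-trihydroxy-3,5-dimethoxyphenyl)propane-1,3-dione (not isolated) | COc1cccc(C(=O)CC(=O)c2c(O)c(OC)c(O)c(OC)c2O)c1OC | intermediate
13 | 5,7-dihydroxy-6,8,2',3'-tetramethoxyflavone | COc1cccc(-c2cc(=O)c3c(O)c(OC)c(O)c(OC)c3o2)c1OC | target

**Step count**

Total step count: 5. Longest linear sequence: 4 steps (steps 1, 2, 3 and 5); step 4 is a one-step side branch.

**Steps most likely to fail**

1. Step 5. At 240 °C the triol may be lost to oxidative or thermal decomposition faster than its ring carbon is acylated. The aroylketene may also be consumed by dimerisation, or the ring may attack the ketone carbonyl instead (coumarin pathway).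
Fallback: it sets out from 4 and 5 and rejoins the route at diketone 12, which is then closed to 13. Friedel–Crafts/Fries C-acetylation of 4 at its only ring C–H (Ac2O, BF3·OEt2, rt, then aqueous NaOAc) should give 1-(2,4,6-trihydroxy-3,5-dimethoxyphenyl)ethan-1-one F1. Acid 5 is converted with SOCl2 (cat. DMF, toluene, 70 °C) into 2,3-dimethoxybenzoyl chloride F2. F1 is treated with LiN(SiMe3)2 (5 equiv, THF, −78 °C) and then with F2; the ketone enolate of the polyanion is aroylated at carbon and acidification gives 12, here isolated. Cyclodehydration of 12 (AcOH, cat. H2SO4, 95 °C) should give 13. The same symmetry of ring A fixes the substitution pattern.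

2. Step 2. Substitution at the second bromide may stall, since it is flanked by two benzyloxy groups on a ring that has become more electron-rich. Reductive loss of bromine or attack of methoxide on a benzyl group may then overtake it.
Fallback: it sets out from 1, returns at 3, and bypasses step 1 as well. Vilsmeier–Haack formylation of 1 (POCl3, DMF, then aqueous NaOAc) gives 2,4,6-tris(benzyloxy)benzaldehyde F3. Baeyer–Villiger oxidation (mCPBA, CH2Cl2) gives 2,4,6-tris(benzyloxy)phenyl formate F4, which is methanolysed (K2CO3, MeOH, argon) to 2,4,6-tris(benzyloxy)phenol F5. O-Methylation (MeI, K2CO3, DMF) gives 1,3,5-tris(benzyloxy)-2-methoxybenzene F6. The same three operations at one of its two equivalent ring C–H positions give in turn 2,4,6-tris(benzyloxy)-3-methoxybenzaldehyde F7, 2,4,6-tris(benzyloxy)-3-methoxyphenyl formate F8 and 2,4,6-tris(benzyloxy)-3-methoxyphenol F9, and methylation of F9 gives 3. No aryl halide substitution is involved.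

3. Step 3. The electron-rich triol may oxidise in air to quinonoid material while the catalyst is filtered off and the solution is concentrated.
Fallback: it sets out from 3 and returns at 4. After hydrogenolysis (H2, Pd/C, EtOAc), hydrogen is replaced by argon and the mixture is acetylated in the same flask before any contact with air (Ac2O, pyridine, cat. DMAP). This should give 2,4-dimethoxybenzene-1,3,5-triyl triacetate F10, which is air-stable and can be filtered, purified and stored. Acid transesterification of F10 (degassed HCl in MeOH, argon, rt to 40 °C) and evaporation of the volatiles releases 4 in the vessel in which step 5 is then run.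

**Further compounds**

F1 | step 5 | 1-(2,4,6-trihydroxy-3,5-dimethoxyphenyl)ethan-1-one | CC(=O)c1c(O)c(OC)c(O)c(OC)c1O
F2 | step 5 | 2,3-dimethoxybenzoyl chloride | COc1cccc(C(=O)Cl)c1OC
F3 | step 2 | 2,4,6-tris(benzyloxy)benzaldehyde | O=Cc1c(OCc2ccccc2)cc(OCc2ccccc2)cc1OCc1ccccc1
F4 | step 2 | 2,4,6-tris(benzyloxy)phenyl formate | O=COc1c(OCc2ccccc2)cc(OCc2ccccc2)cc1OCc1ccccc1
F5 | step 2 | 2,4,6-tris(benzyloxy)phenol | Oc1c(OCc2ccccc2)cc(OCc2ccccc2)cc1OCc1ccccc1
F6 | step 2 | 1,3,5-tris(benzyloxy)-2-methoxybenzene | COc1c(OCc2ccccc2)cc(OCc2ccccc2)cc1OCc1ccccc1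
F7 | step 2 | 2,4,6-tris(benzyloxy)-3-methoxybenzaldehyde | COc1c(OCc2ccccc2)cc(OCc2ccccc2)c(C=O)c1OCc1ccccc1
F8 | step 2 | 2,4,6-tris(benzyloxy)-3-methoxyphenyl formate | COc1c(OCc2ccccc2)cc(OCc2ccccc2)c(OC=O)c1OCc1ccccc1
F9 | step 2 | 2,4,6-tris(benzyloxy)-3-methoxyphenol | COc1c(OCc2ccccc2)cc(OCc2ccccc2)c(O)c1OCc1ccccc1
F10 | step 3 | 2,4-dimethoxybenzene-1,3,5-triyl triacetate | COc1c(OC(C)=O)cc(OC(C)=O)c(OC)c1OC(C)=O
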